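Two numbers and one verdict are asked of you here.

the same everywhere: X 32 mM
- epsilon: D 2 M; Q 0.019 M; temperature 28 °C; run made earlier
- delta: D 2 M; Q 0.085 M; temperature 44 °C; run made earlier
- alpha: D 2.1 M; Q 0.060 M; temperature 28 °C; run made earlier
- green: D 2.0 M; Q 0.0600 M; at 20 °C until 40 h, from then on at 50 °C; time 5.0 d
- grey: D 1.2 M; Q 0.0150 M; at 50 °C throughout; time 5.0 d

epsilon run (percent of the D charged)

| time / d | G / % |
|---|---|
| 0.125 | 15.5 |
| 0.417 | 40.1 |
| 0.625 | 50.9 |
| 1.04 | 68.1 |
| 1.67 | 82.7 |
| 2.08 | 89.8 |
| 2.50 | 90.1 |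

delta run (percent of the D charged)

| time / h | G / % |
|---|---|
| 1.50 | 28.0 |
| 2.50 | 41.8 |
| 4.00 | 53.1 |
| 5.00 | 56.8 |
| 8.00 | 67.7 |
| 12.0 | 76.4 |
| 20.0 | 79.3 |

alpha run (percent of the D charged)

| time / d | G / % |
|---|---|
| 0.208 | 22.4 |
| 0.625 | 45.7 |
| 1.25 | 61.9 |
| 1.67 | 70.3 |
| 2.50 | 77.1 |

(each reading ± 1 percentage point)

1. the winner by amount of G, in percent of the D charged; "neither" if no more than 2 percentage points parts them (green / grey / neither)
2. how much G is there at the end, in percent of the D charged: green
3. how much G is there at the end, in percent of the D charged: grey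



Start with the runs. With [Q] above [X], delta and alpha bend away early, while epsilon, with [Q] at 0.019 M below [X] at 32 mM, climbs to 90.1%. So suppose X starts chains and each Q kills one. If D and Q are both lost in proportion to the same active amount, that amount cancels. The logarithm of D's fall divided by the logarithm of Q's fall is then a constant, the reach, a selectivity factor between growing and dying. With [Q] above [X] and each X lost to one Q, Q's fall ends at charged [Q] minus charged [X].

You have two ways to green. Delta's last reading, 79.3%, gives a reach of 3.33, and that puts green at 92.1%. Replace the falling [Q] by its mean and you get 91.2%, so the logarithm buys little. Alpha, with green's own [Q] and [X], gives a reach of 1.93, which would leave green at alpha's last reading, 77.1%. The two part, and alpha is the one that cheats: its last interval gained 6.8 percentage points, more than delta's 2.9 points, so it was still climbing. I commit to delta's figure, knowing that green's cool 40 h may lower it.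

In grey, [X] exceeds [Q] by 17.0 mM, so the logarithm has no finite value and the reach sets no ceiling. Epsilon, also short of Q, made 90.1% in 2.50 d, and grey gets 5.0 d at 50 °C, so I expect it near full.

The forecast, on the ground “This fits Q killing initiator”, names grey: green 89% (83% to 93%), grey 99% (94% to 100%). My green stands above its number, inside its range.

The flasks give green 92.4% and grey 100%, so grey wins.

    D + L → G + L, rate k1*[L]*[D] (k = 0.710 M⁻¹ h⁻¹, Ea = 78.0 kJ mol⁻¹)
    D + X → L + G (k = 0.850 M⁻¹ h⁻¹, Ea = 70.0 kJ mol⁻¹)
    L + Q → Z (k = 0.330 M⁻¹ h⁻¹, Ea = 60.0 kJ mol⁻¹)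
    2 X ⇌ E (K = 7400 M⁻¹, k = 0.980 M⁻¹ h⁻¹, Ea = 55.0 kJ mol⁻¹, ΔH = −19.0 kJ mol⁻¹)
    (constants at 20 °C)

With 7.6% of D and 48% of Q left, green's own reach comes to 3.46, beside delta's 3.33. Now take a neighbour of green, charged with 0.036 M of Q. With each X lost to one Q, its [Q] ends at 4.00 mM, and delta's reach then gives 99.9%. The neighbour gives 99.9%, more than green, with 17% of its Q left.

(The data come from a simulation with constants of no real substance; noise was put on by code.)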